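**Plan**
- Last cut: the silyl ether on the cyclopentanol oxygen.
- Key cut, two bonds in one retro-step: the lactone O–C bond at the tertiary cyclopentane/cyclohexane ring-fusion carbon and the CH2–CH(OH) bond of the cyclohexane. The enabling feature is that the secondary carbinol carbon and the tertiary acyloxy carbon are 1,3-related across one CH2 (Prins retron), while the acyl carbon sits on the quaternary pyran carbon next to the carbinol, 1,4 to the tertiary carbon, so an ester on a 2-formyl-dihydropyran can bridge the new ring.
- The precursor, a tert-butyl 2-formyl-3,6-dihydro-2H-pyran-2-carboxylate with a 2-methylidenecyclopentyl group at C3, is cut at the formyl C–C bond (enolate formylation), the nonenyl C–C bond at C6 (oxocarbenium alkenylation), the ring C4=C5 bond (metathesis) with its acetal C–O bond, and C2–C3 (glyoxylate aldol).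
- Forward ring order: cyclopentane (chiral pool), then dihydropyran, then cyclohexane and bridging δ-lactone together in the key step.
- Stereochemistry: the two cyclopentane centres come from enantiopure cis-4-acetoxycyclopentenol by stereoretentive allylation; pyran C3 from the organocatalyst; C6 from axial attack trans to the ester; quaternary C2 from enolate formylation anti to its neighbours; the carbinol and the tertiary lactone carbon from the key step (chair transition state and bridging geometry).

Key step: step 14

Assumption: the (R)-diarylprolinol is taken to give the (2S,3R)-anti aldol 10 by analogy with the usual facial sense of this catalyst class (the mirror-image catalyst would be used otherwise), and tert-butyl glyoxylate is taken as a catalogue compound.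

Step 1
Reactants: 1 (1R,4S)-cis-4-acetoxycyclopent-2-en-1-ol; 2 dimethyl malonate
Product: 3 dimethyl 2-[(1S,4R)-4-hydroxycyclopent-2-en-1-yl]propanedioate
Conditions: NaH, 2, THF, 0 °C; then 1, Pd(PPh3)4 (3 mol%), THF, rt to 45 °C
Reagents that add atoms: none
Why: Tsuji–Trost allylic alkylation: zerovalent palladium ionises the acetate with inversion and the soft malonate attacks anti to the metal at the terminus remote from the carbinol, so the new C–C bond should form with net retention, cis to the hydroxyl.

Step 2
Reactants: 3 dimethyl 2-[(1S,4R)-4-hydroxycyclopent-2-en-1-yl]propanedioate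
Product: 4 methyl 2-[(1R,4R)-4-hydroxycyclopent-2-en-1-yl]acetate
Conditions: LiCl, H2O, DMSO, 150 °C
Reagents that add atoms: none
Why: Krapcho dealkoxycarbonylation (chloride demethylation, then decarboxylation) should remove one ester without touching either stereocentre.

Step 3
Reactants: 4 methyl 2-[(1R,4R)-4-hydroxycyclopent-2-en-1-yl]acetate
Product: 5 methyl 2-[(1R,4R)-4-(tert-butyldimethylsilyloxy)cyclopent-2-en-1-yl]acetate
Conditions: TBSCl, imidazole, DMF, rt
Reagents that add atoms: tert-butyldimethylsilyl chloride, CC(C)(C)[Si](C)(C)Cl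
Why: Standard silylation of a secondary allylic alcohol; the silyl ether should survive all later steps and is removed last.

Step 4
Reactants: 5 methyl 2-[(1R,4R)-4-(tert-butyldimethylsilyloxy)cyclopent-2-en-1-yl]acetate
Product: 6 methyl 2-[(1R,4R)-4-(tert-butyldimethylsilyloxy)-2-oxocyclopentyl]acetate
Conditions: PdCl2 (10 mol%), CuCl, O2 (1 atm), DMF/H2O 7:1, rt
Reagents that add atoms: water, O
Why: Wacker oxidation with divalent palladium of an internal allylic ether: water should attack the alkene carbon remote from the silyloxy-bearing carbon, giving the β-silyloxy ketone next to the side-chain carbon under conditions mild enough to leave the new α-stereocentre intact.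

Step 5
Reactants: 6 methyl 2-[(1R,4R)-4-(tert-butyldimethylsilyloxy)-2-oxocyclopentyl]acetate
Product: 7 methyl 2-[(1R,4R)-4-(tert-butyldimethylsilyloxy)-2-methylidenecyclopentyl]acetate
Conditions: Zn, CH2Br2, TiCl4, THF/CH2Cl2, 0 °C to rt
Reagents that add atoms: dibromomethane, BrCBr
Why: Takai–Lombardo methylenation is non-basic, so the ketone should be converted to the exocyclic alkene without α-epimerisation, β-elimination of the silyloxy group or attack on the ester.

Step 6
Reactants: 7 methyl 2-[(1R,4R)-4-(tert-butyldimethylsilyloxy)-2-methylidenecyclopentyl]acetate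
Product: 8 2-[(1R,4R)-4-(tert-butyldimethylsilyloxy)-2-methylidenecyclopentyl]acetaldehyde
Conditions: DIBAL-H (1.05 equiv), CH2Cl2, −78 °C; Rochelle salt
Reagents that add atoms: none
Why: Partial ester reduction through the aluminium hemiacetal, which is stable at −78 °C, should stop at the aldehyde.

Step 7
Reactants: 8 2-[(1R,4R)-4-(tert-butyldimethylsilyloxy)-2-methylidenecyclopentyl]acetaldehyde; 9 tert-butyl glyoxylate
Product: 10 tert-butyl (2S,3R)-3-[(1R,4R)-4-(tert-butyldimethylsilyloxy)-2-methylidenecyclopentyl]-2-hydroxy-4-oxobutanoate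
Conditions: (R)-α,α-bis[3,5-bis(trifluoromethyl)phenyl]-2-pyrrolidinemethanol (10 mol%), MeCN, H2O (3 equiv), rt; used crude
Reagents that add atoms: none
Why: Diarylprolinol-catalysed enamine cross-aldol with a non-enolisable, highly electrophilic glyoxylate; the catalyst should set C3 and the anti C2 carbinol, overriding the remote ring stereocentre.

Step 8
Reactants: 10 tert-butyl (2S,3R)-3-[(1R,4R)-4-(tert-butyldimethylsilyloxy)-2-methylidenecyclopentyl]-2-hydroxy-4-oxobutanoate
Product: 11 tert-butyl (2S,3R)-3-[(1R,4R)-4-(tert-butyldimethylsilyloxy)-2-methylidenecyclopentyl]-2-hydroxypent-4-enoate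
Conditions: Ph3PCH3Br, KOtBu, THF, −78 to 0 °C (excess ylide, crude 10 added cold)
Reagents that add atoms: methyltriphenylphosphonium bromide, C[P+](c1ccccc1)(c1ccccc1)c1ccccc1.[Br-]
Why: Wittig methylenation of a β-hydroxy aldehyde with excess ylide at low temperature should give the vinyl group before the aldehyde α-centre can epimerise; the tert-butyl ester is inert to the ylide.

Step 9
Reactants: 11 tert-butyl (2S,3R)-3-[(1R,4R)-4-(tert-butyldimethylsilyloxy)-2-methylidenecyclopentyl]-2-hydroxypent-4-enoate; 12 methacrolein dimethyl acetal (3,3-dimethoxy-2-methylprop-1-ene)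
Product: 13 tert-butyl (2S,3R)-3-[(1R,4R)-4-(tert-butyldimethylsilyloxy)-2-methylidenecyclopentyl]-2-[(1-methoxy-2-methylprop-2-en-1-yl)oxy]pent-4-enoate (both acetal epimers)
Conditions: 12 (excess), PPTS (cat.), toluene, 40 °C, reduced pressure
Reagents that add atoms: none
Why: Acid-catalysed transacetalisation, driven by removal of methanol, should give the mixed acetal; the acetal centre is lost later, so its configuration is immaterial.

Step 10
Reactants: 13 mixed acetal
Product: 14 tert-butyl (2S,3R)-3-[(1R,4R)-4-(tert-butyldimethylsilyloxy)-2-methylidenecyclopentyl]-6-methoxy-5-methyl-3,6-dihydro-2H-pyran-2-carboxylate (both C6 epimers)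
Conditions: second-generation Grubbs catalyst (5 mol%), CH2Cl2, 40 °C
Reagents that add atoms: none
Why: Ring-closing metathesis between the vinyl and isopropenyl groups should close the six-membered ring with a trisubstituted alkene; the exocyclic methylene cannot form a viable ring and should stay untouched.

Step 11
Reactants: 15 (E)-non-1-en-1-ylboronic acid
Product: 16 potassium (E)-non-1-en-1-yltrifluoroborate
Conditions: KHF2, MeOH/H2O, rt
Reagents that add atoms: potassium hydrogen difluoride, [K+].[F-].F
Why: Standard conversion of a boronic acid into its bench-stable trifluoroborate with retention of alkene geometry.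

Step 12
Reactants: 14 tert-butyl 6-methoxy-dihydropyran-2-carboxylate; 16 potassium (E)-non-1-en-1-yltrifluoroborate
Product: 17 tert-butyl (2S,3R,6R)-3-[(1R,4R)-4-(tert-butyldimethylsilyloxy)-2-methylidenecyclopentyl]-5-methyl-6-[(E)-non-1-en-1-yl]-3,6-dihydro-2H-pyran-2-carboxylate
Conditions: BF3·OEt2, MeCN/CH2Cl2, −40 to −10 °C
Reagents that add atoms: none
Why: Ferrier-type C-glycosylation: BF3 ionises the allylic acetal to the unsaturated oxocarbenium ion, and the alkenyl borane should add at the oxocarbenium carbon pseudo-axially, trans to the C2 ester and therefore cis to the C3 cyclopentyl group, with ipso substitution at boron keeping the E geometry.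

Step 13
Reactants: 17 tert-butyl 6-nonenyl-dihydropyran-2-carboxylate
Product: 19 tert-butyl (2S,3R,6R)-3-[(1R,4R)-4-(tert-butyldimethylsilyloxy)-2-methylidenecyclopentyl]-2-formyl-5-methyl-6-[(E)-non-1-en-1-yl]-3,6-dihydro-2H-pyran-2-carboxylate, via lithium ester enolate 18 (not isolated)
Conditions: LDA, THF, −78 °C; HCO2Me, −78 °C; AcOH, −78 °C
Reagents that add atoms: methyl formate, COC=O
Why: Crossed Claisen C-formylation of a fully substituted ester enolate: allylic 1,3-strain should turn the C3 cyclopentyl group pseudo-axial, so the formate enters anti to it and to the C6 nonenyl group, placing the formyl group trans and the ester cis to both.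

Step 14
Reactants: 19 tert-butyl 2-formyl-dihydropyran-2-carboxylate
Product: 22 O-TBS ether of the target (silyl group on the cyclopentanol oxygen), via tertiary cyclopentyl cation zwitterion 20 (not isolated), via tert-butoxy dioxocarbenium zwitterion 21 (not isolated)
Conditions: BF3·OEt2 (1.5 equiv), CH2Cl2, −78 to −30 °C; aq. NaHCO3
Reagents that add atoms: none
Why: Proposed new method: BF3 binds the formyl oxygen of the highly electrophilic α-alkoxy-α-carboxy aldehyde, the CH2 terminus of the exocyclic 1,1-disubstituted alkene adds to the formyl carbon (Prins manifold; 6-exo-trig at C=O and endo at the alkene, so the cation develops at the tertiary cyclopentyl carbon), and the carbonyl oxygen of the neighbouring tert-butyl ester then captures that cation across the ring (six-membered O-closure onto a trigonal cation, boat cyclohexane, giving the 2-oxabicyclo[2.2.2]octan-3-one) with loss of 2-methylpropene, which makes the C–O bond formation irreversible. The closest known reaction types are Lewis-acid Prins and type 2 carbonyl-ene cyclisations of alkenyl aldehydes, cation-olefin cyclisations terminated by a carboxyl group, and the acid-catalysed lactonisation of 4-alkylcyclohex-3-ene-1-carboxylic acids to the same bridged lactone ring. The carbinol centre is set in a chair transition state fixed by the trans ring fusion to the dihydropyran (ring oxygen equatorial, ester axial): monodentate BF3 should place the complexed oxygen axial, anti to the bulky axial ester and away from its dipole, which gives the hydroxyl anti to the lactone bridge as in the target. The tertiary centre has no freedom, because the ester can reach the cation only on its own face, and this also fixes the cis fusion of the cyclopentane with the lactone oxygen syn to the ring-fusion hydrogen. The step needs capture of the cation to outrun proton loss and the formyl group to be activated in preference to the bis-allylic ether; the first should be secured by the 1,4-disposition of ester and cation and the irreversible loss of the tert-butyl group, the second by the low temperature and the much higher Lewis basicity and electrophilicity of the formyl ester.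

Step 15
Reactants: 22 O-TBS ether of the target
Product: 23 CNP0127096.2 (target)
Conditions: HF·pyridine, pyridine/THF, 0 °C to rt
Reagents that add atoms: none
Why: Buffered fluoride desilylation of a secondary silyl ether should leave the bridged lactone, the bis-allylic ether and both alkenes untouched.

**Compound list**
1 | (1R,4S)-cis-4-acetoxycyclopent-2-en-1-ol | O[C@H]1C=C[C@@H](OC(C)=O)C1 | starting material
2 | dimethyl malonate | COC(=O)CC(=O)OC | starting material
3 | dimethyl 2-[(1S,4R)-4-hydroxycyclopent-2-en-1-yl]propanedioate | O[C@H]1C=C[C@@H](C(C(=O)OC)C(=O)OC)C1 | intermediate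
4 | methyl 2-[(1R,4R)-4-hydroxycyclopent-2-en-1-yl]acetate | O[C@H]1C=C[C@@H](CC(=O)OC)C1 | intermediate
5 | methyl 2-[(1R,4R)-4-(tert-butyldimethylsilyloxy)cyclopent-2-en-1-yl]acetate | CC(C)(C)[Si](C)(C)O[C@H]1C=C[C@@H](CC(=O)OC)C1 | intermediate
6 | methyl 2-[(1R,4R)-4-(tert-butyldimethylsilyloxy)-2-oxocyclopentyl]acetate | CC(C)(C)[Si](C)(C)O[C@H]1CC(=O)[C@@H](CC(=O)OC)C1 | intermediate
7 | methyl 2-[(1R,4R)-4-(tert-butyldimethylsilyloxy)-2-methylidenecyclopentyl]acetate | CC(C)(C)[Si](C)(C)O[C@H]1CC(=C)[C@@H](CC(=O)OC)C1 | intermediate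
8 | 2-[(1R,4R)-4-(tert-butyldimethylsilyloxy)-2-methylidenecyclopentyl]acetaldehyde | CC(C)(C)[Si](C)(C)O[C@H]1CC(=C)[C@@H](CC=O)C1 | intermediate
9 | tert-butyl glyoxylate | O=CC(=O)OC(C)(C)C | starting material
10 | tert-butyl (2S,3R)-3-[(1R,4R)-4-(tert-butyldimethylsilyloxy)-2-methylidenecyclopentyl]-2-hydroxy-4-oxobutanoate | O=C[C@H]([C@H]1C[C@@H](O[Si](C)(C)C(C)(C)C)CC1=C)[C@H](O)C(=O)OC(C)(C)C | intermediate
11 | tert-butyl (2S,3R)-3-[(1R,4R)-4-(tert-butyldimethylsilyloxy)-2-methylidenecyclopentyl]-2-hydroxypent-4-enoate | C=C[C@H]([C@H]1C[C@@H](O[Si](C)(C)C(C)(C)C)CC1=C)[C@H](O)C(=O)OC(C)(C)C | intermediate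
12 | methacrolein dimethyl acetal | COC(OC)C(C)=C | starting material
13 | tert-butyl (2S,3R)-3-[(1R,4R)-4-(tert-butyldimethylsilyloxy)-2-methylidenecyclopentyl]-2-[(1-methoxy-2-methylprop-2-en-1-yl)oxy]pent-4-enoate, acetal epimers | C=C[C@H]([C@H]1C[C@@H](O[Si](C)(C)C(C)(C)C)CC1=C)[C@H](OC(OC)C(C)=C)C(=O)OC(C)(C)C | intermediate
14 | tert-butyl (2S,3R)-3-[(1R,4R)-4-(tert-butyldimethylsilyloxy)-2-methylidenecyclopentyl]-6-methoxy-5-methyl-3,6-dihydro-2H-pyran-2-carboxylate, C6 epimers | COC1O[C@H](C(=O)OC(C)(C)C)[C@@H]([C@H]2C[C@@H](O[Si](C)(C)C(C)(C)C)CC2=C)C=C1C | intermediate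
15 | (E)-non-1-en-1-ylboronic acid | CCCCCCC/C=C/B(O)O | starting material
16 | potassium (E)-non-1-en-1-yltrifluoroborate | CCCCCCC/C=C/[B-](F)(F)F.[K+] | intermediate
17 | tert-butyl (2S,3R,6R)-3-[(1R,4R)-4-(tert-butyldimethylsilyloxy)-2-methylidenecyclopentyl]-5-methyl-6-[(E)-non-1-en-1-yl]-3,6-dihydro-2H-pyran-2-carboxylate | CCCCCCC/C=C/[C@H]1O[C@H](C(=O)OC(C)(C)C)[C@@H]([C@H]2C[C@@H](O[Si](C)(C)C(C)(C)C)CC2=C)C=C1C | intermediate
18 | lithium ester enolate of 17 (C2 trigonal) | CCCCCCC/C=C/[C@H]1OC(=C([O-])OC(C)(C)C)[C@@H]([C@H]2C[C@@H](O[Si](C)(C)C(C)(C)C)CC2=C)C=C1C.[Li+] | intermediate (not isolated)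
19 | tert-butyl (2S,3R,6R)-3-[(1R,4R)-4-(tert-butyldimethylsilyloxy)-2-methylidenecyclopentyl]-2-formyl-5-methyl-6-[(E)-non-1-en-1-yl]-3,6-dihydro-2H-pyran-2-carboxylate | CCCCCCC/C=C/[C@H]1O[C@@](C=O)(C(=O)OC(C)(C)C)[C@@H]([C@H]2C[C@@H](O[Si](C)(C)C(C)(C)C)CC2=C)C=C1C | intermediate
20 | tertiary cyclopentyl cation zwitterion (cyclohexane closed, BF3-bound alkoxide on the new carbinol, ester still open) | CCCCCCC/C=C/[C@H]1O[C@]2(C(=O)OC(C)(C)C)[C@H](O[B-](F)(F)F)C[C+]3C[C@H](O[Si](C)(C)C(C)(C)C)C[C@@H]3[C@H]2C=C1C | intermediate (not isolated)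
21 | tert-butoxy dioxocarbenium zwitterion (lactone C–O bond formed, tert-butyl still attached) | CCCCCCC/C=C/[C@H]1O[C@@]23C(=[O+]C(C)(C)C)O[C@]4(C[C@H](O[Si](C)(C)C(C)(C)C)C[C@@H]4[C@H]2C=C1C)C[C@H]3O[B-](F)(F)F | intermediate (not isolated)
22 | O-TBS ether of the target: tetracyclic bridged lactone with free hydroxyl on the cyclohexane and the silyl ether on the cyclopentane | CCCCCCC/C=C/[C@H]1O[C@@]23C(=O)O[C@]4(C[C@H](O[Si](C)(C)C(C)(C)C)C[C@@H]4[C@H]2C=C1C)C[C@H]3O | intermediate
23 | CNP0127096.2: (E)-non-1-enyl methyl-dihydropyran fused to a 2-oxabicyclo[2.2.2]octan-3-one that carries a secondary hydroxyl and a cis-fused hydroxycyclopentane | CCCCCCC/C=C/[C@H]1O[C@@]23C(=O)O[C@]4(C[C@H](O)C[C@@H]4[C@H]2C=C1C)C[C@H]3O | target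

**Count:** 15 steps in total; longest linear sequence 14 steps (steps 1–10 and 12–15; step 11 is a one-step side branch).

**Steps most likely to fail**

Step 14 (proposed new method). The tertiary cation may lose a proton (ene outcome) faster than the ester captures it, the Lewis acid may ionise the bis-allylic ether, or a chelated transition state may invert the carbinol centre. The fallback uses known chemistry and sets out from 19. Me2AlCl (CH2Cl2, −78 °C) effects the carbonyl-ene cyclisation to the tricyclic homoallylic alcohol tert-butyl ester F1, in which the cyclohexane is closed and the double bond lies in the cyclopentene. A cobalt-catalysed hydrogen-atom-transfer hydro-acyloxylation then forms the same tertiary C–O bond by radical-polar crossover without strong acid: N,N'-bis(3,5-di-tert-butylsalicylidene)-1,2-cyclohexanediaminocobalt (divalent cobalt), N-fluoro-2,4,6-trimethylpyridinium tetrafluoroborate and PhSiH3 in trifluorotoluene at rt, with loss of the tert-butyl group. The route is rejoined at 22.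

Step 12. Facial selectivity at the oxocarbenium carbon may be poor, the nucleophile may attack the vinylogous ring carbon, or the acid may move the exocyclic double bond or remove the silyl group. The fallback sets out from 14. Potassium non-1-yn-1-yltrifluoroborate F2 (from commercial non-1-yne with n-BuLi, B(OMe)3 and KHF2) and BF3·OEt2 should give the 6-alkynyl dihydropyran F3; the slim alkynyl nucleophile has well-precedented axial delivery. Trans-hydrosilylation with [Cp*Ru(MeCN)3]PF6 and (EtO)3SiH gives the (Z)-alkenylsilane F4, and protodesilylation with AgF (THF/MeOH/H2O) gives the E-alkene. The route is rejoined at 17.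

Step 13. C-formylation may be incomplete or reversible, the α-allyloxy enolate may undergo [2,3]-sigmatropic rearrangement if it warms, or the formyl group may be lost on work-up. The fallback sets out from 17. The same enolate is trapped at −78 °C with monomeric formaldehyde (gas from cracked paraformaldehyde), an irreversible aldol that should give the hydroxymethyl ester F5 anti to both ring substituents. Dess–Martin periodinane (NaHCO3, CH2Cl2) then gives the aldehyde, and the route is rejoined at 19.

Further compounds
F1 | step 14 | tricyclic carbonyl-ene product: tert-butyl ester with free carbinol on the new cyclohexane and the double bond in the cyclopentene | CCCCCCC/C=C/[C@H]1O[C@]2(C(=O)OC(C)(C)C)[C@H](O)CC3=C[C@H](O[Si](C)(C)C(C)(C)C)C[C@@H]3[C@H]2C=C1C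
F2 | step 12 | potassium non-1-yn-1-yltrifluoroborate | CCCCCCCC#C[B-](F)(F)F.[K+]
F3 | step 12 | tert-butyl (2S,3R,6S)-3-[(1R,4R)-4-(tert-butyldimethylsilyloxy)-2-methylidenecyclopentyl]-5-methyl-6-(non-1-yn-1-yl)-3,6-dihydro-2H-pyran-2-carboxylate | CCCCCCCC#C[C@H]1O[C@H](C(=O)OC(C)(C)C)[C@@H]([C@H]2C[C@@H](O[Si](C)(C)C(C)(C)C)CC2=C)C=C1C
F4 | step 12 | (Z)-alkenylsilane: the 6-[(Z)-2-(triethoxysilyl)non-1-en-1-yl] analogue of 17 | CCCCCCC/C([Si](OCC)(OCC)OCC)=C/[C@H]1O[C@H](C(=O)OC(C)(C)C)[C@@H]([C@H]2C[C@@H](O[Si](C)(C)C(C)(C)C)CC2=C)C=C1C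
F5 | step 13 | tert-butyl (2S,3R,6R)-3-[(1R,4R)-4-(tert-butyldimethylsilyloxy)-2-methylidenecyclopentyl]-2-(hydroxymethyl)-5-methyl-6-[(E)-non-1-en-1-yl]-3,6-dihydro-2H-pyran-2-carboxylate | CCCCCCC/C=C/[C@H]1O[C@@](CO)(C(=O)OC(C)(C)C)[C@@H]([C@H]2C[C@@H](O[Si](C)(C)C(C)(C)C)CC2=C)C=C1C
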